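## The problem

Compound 33 is a germacranolide in which a ten-membered carbocycle (C1 = enone CH, C2 = ketone, C3 = CH2, C4 = CHMe, C5 = CH–O-acyl, C6 = CHOH, C7, C8 = CH–O, C9 = CH2, C10 = CMe) is trans-fused at C7–C8 to an α-methylene-γ-butyrolactone (C11 on C7 with exocyclic C13, carbonyl C12, ring oxygen on C8). A synthesis must close the medium ring end to end at some bond and must deliver the C10=C1 alkene as the Z isomer (C9 cis to C2), which is best fixed in a fragment before the ring exists. Five contiguous stereocentres, C4 (S), C5 (R), C6 (R), C7 (R) and C8 (R), lie all-syn along the C3–C9 zig-zag, and the (2R,3S)-2,3-dimethyloxirane-2-carboxylate adds two more that are independent of the core. C4 and C5 can be made together; the C5 oxygen can then steer C6 by chelation, while C8, if it arrives on a preformed butenolide, steers C7 (trans across the lactone) and, through a cyclic allylation transition state, C6 as well. Three oxygens must be told apart, O5 (ester), O6 (free) and O8 (lactone); O6 and O8 are both γ to C12, so the wrong lactone is one transesterification away, and an O5→O6 acyl shift threatens any basic step at the end. The α-methylene lactone (a Michael acceptor that can isomerise into the ring), the enone with its vinylogously acidic C9 methylene next to the C8 acyloxy leaving group, and the glycidic ester rule out strong base, hard nucleophiles and hydride late in the route. The key step is possible because the C2 carbonyl and O5 are 1,4-related with the C4 methyl between them: C2–C3–C4–C5–O is an opened cis-4-methyl-γ-butyrolactone whose C5 substituent (C6) is a carboxyl-level carbon, that is, the homoenolate adduct of crotonaldehyde and a glyoxylate.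

## Retrosynthesis

**O5 ester and O6 silyl ether (33 ⇒ 32 ⇒ 26 + 30).** The last bonds cut are the O6–Si bond and the O5–acyl bond. The epoxy acid 30 is attached at the end so that the glycidic ester never meets hydride, organometallic reagents or divalent chromium. O6 has to be masked while O5 is acylated, which is why 26 carries a silyl ether there. Acid 30 goes back through epoxy alcohol 29 and allylic alcohol 28 to tiglic acid 27; a reagent-controlled epoxidation sets both epoxide centres.

**Ring closure at C1–C2 (26 ⇒ 25 ⇒ 24 ⇒ 23).** The ten-membered ring is opened at C1–C2, giving the acyclic aldehyde/Z-alkenyl iodide 23. A closure at C9–C10 by radical addition to an ynone was considered for this bond set. It leaves the alkene geometry to a hydrogen-atom transfer and offers the α-methylene lactone as a competing acceptor. A closure at C6–C7 would have to create three stereocentres in a macrocyclisation. The C1–C2 cut asks only for a Nozaki–Hiyama–Kishi addition that keeps the alkene geometry; the carbinol it makes at C2 is oxidised to the enone (24 to 25), and 25 is unmasked at O5 to give 26.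

**Fragment union at C6–C7 (23 ⇒ 22 ⇒ 21 ⇒ 20 ⇒ 8 + 19).** Cutting C6–C7 separates the C2–C6 aldehyde 8 from the bromomethyl butenolide 19. Because the O8–C12 lactone is already closed in 19, the O6/O8 lactone question never arises. The forward Barbier allylation must attack through C7, anti to the C8 side chain, and through a cyclic transition state that also fixes C6. The C5 PMB ether in 8 makes the chelated face of the aldehyde the same face the reagent demands. Protecting-group changes (20 to 21 to 22) and one oxidation (22 to 23) lie between the union and the ring closure.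

**Butenolide fragment (19 ⇒ 18 ⇒ 15 + 16; 15 ⇒ 12 ⇒ 11 ⇒ 9 + 10).** The butenolide C7=C11 bond is cut by ring-closing metathesis to ester 18, made from alcohol 15 and acid 16 (through its chloride 17). The Z-iodoalkene of 15 comes from carboalumination of alkyne 12 with hydroxyl-driven isomerisation (through alanes 13 and 14), which puts the C10 methyl and the correct geometry in one operation. C8 is set by kinetic resolution of racemic 11, the propargylation product of acrolein 9 and propargyl bromide 10.

**C2–C6 fragment (8 ⇒ 7 ⇒ 6 ⇒ 5 ⇒ 4 ⇒ 3).** Aldehyde 8 is traced back by functional-group changes only. Both carbonyls of lactone ester 3 are reduced to triol 4. The 1,2-diol is tied as the p-methoxybenzylidene acetal 5, the remote C2 hydroxyl is silylated (6), and reductive opening places the PMB group on O5 and frees C6–OH (7) for oxidation. The lactone oxygen of 3 thus marks O5 as different from O6, and C2, reduced for protection, returns to the ketone level after the ring closure.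

**Key disconnection (3 ⇒ 1 + 2).** The C4–C5 and O5–C2 bonds of 3 are cut together, giving crotonaldehyde 1 and ethyl glyoxylate 2. No other cut makes the C4/C5 pair from two achiral commodity aldehydes in one catalytic step. The forward reaction needs homoenolate rather than acyl-anion reactivity, cis selectivity and catalyst control of the absolute configuration.

## Roads not taken

**Alternative 1:** The lactone carbons would be attached by cutting C11–C7 and C12–C8. An amide tethered through an O6–C13 ether to the E C7=C8 alkene would be activated to its keteniminium ion and add across the alkene, giving after hydrolysis the cyclobutanone A1 fused to a tetrahydrofuran. The merit is real: ring expansion of A1 to the lactone and β-elimination of the O6–C13 ether would reveal the methylene group and the free C6 hydroxyl together, so O6 needs no protecting group. In that respect it is better than the chosen plan, which pays a silyl ether for O6. Against it: the cyclobutanone in A1 is flanked by two secondary carbons (C8 and C11), so the regiochemistry of oxygen insertion is uncertain. The strongly electrophilic amide activation must tolerate PMB and silyl ethers. The C4–C6 triad has no short source, and the ten-membered ring is left for a later end-to-end closure. The chosen plan sets against the extra protecting group a lactone that is never regiochemically in doubt and a two-carbon-plus-four-carbon entry to C4/C5.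

**Alternative 2:** The ten-membered ring would come from a cis-fused bicyclo[6.2.0]decene silyl enol ether by thermal conrotatory opening of the cyclobutene (C3–C10 σ-bond broken, C10=C1 and C2=C3 formed), giving dienol ether A2. This avoids any end-to-end cyclisation and needs no high dilution, a real advantage over the Nozaki–Hiyama–Kishi closure chosen here. Its weak points are the substrate and the selectivity. A cyclooctane carrying the lactone and four contiguous stereocentres, fused to a cyclobutene with a quaternary methyl-bearing carbon, is at least as hard to make as the target. Conrotation of a cis-fused cyclobutene gives one E and one Z alkene, and which of the two becomes the Z C10=C1 bond in A2 depends on torquoselectivity that the substituents do not obviously control. The chosen plan accepts the entropic cost of a macrocyclisation, but fixes the Z geometry in a small fragment and forms every stereocentre in a reaction with a predictable model.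

**Alternative 3:** The Z-enone would be stored as a six-membered unsaturated lactone. The silyl dienolate A4 would add through its γ-carbon (C9) to a C8 aldehyde carrying C3–C7, and lactonisation (O8–C2) would give dihydropyranone A3, in which C9 and C2 are cis by ring constraint. The geometry is guaranteed by construction, which is as good as or better than the carboalumination used here, and C2 sits at the acid oxidation level ready to become the ketone. Against it: the aldehyde partner with four contiguous stereocentres must be built linearly, and the C8 configuration depends on substrate control from C7. The later ring closure would have to be the attack of a C3 carbanion on the lactone carbonyl of A3, a medium-ring acylation that competes with γ-deprotonation of the unsaturated lactone. The chosen plan obtains the Z geometry in one step from an alkyne and closes the ring with a reaction type established for medium rings.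

Key step: step 1

Assumption: the triazolium salt is used as the antipode that furnishes the (2R,3S) lactone 3.
Remark: ethyl glyoxylate 2 is distilled (cracked from its toluene solution) immediately before use.

## Route

Step 1
Reactants: 1 crotonaldehyde [(E)-but-2-enal]; 2 ethyl glyoxylate
Product: 3 ethyl (2R,3S)-3-methyl-5-oxooxolane-2-carboxylate (cis lactone)
Conditions: cis-2-mesityl-5a,10b-dihydro-4H,6H-indeno[2,1-b][1,2,4]triazolo[4,3-d][1,4]oxazin-2-ium chloride (10 mol %, whichever enantiomer gives 3), DBU (15 mol %), 4 Å MS, THF, rt; 1 added slowly to 2 (2 equiv)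
Reagents that add atoms: none
Why: Carbene-catalysed homoenolate annulation of an enal with an aldehyde: the triazolylidene adds to 1, proton transfer gives the extended hydroxy-enamine, its β-carbon (C4) attacks the aldehyde carbon of 2 (C5), and tautomerisation to the acyl azolium lets the new alkoxide acylate at C2 and release the carbene. The closest known type is the carbene-catalysed annulation of enals with aromatic aldehydes and activated ketones to cis-γ-butyrolactones; the electrophile here is a small, highly activated aliphatic aldehyde. The one ring closes by 5-exo-trig O-acylation of the acyl azolium. C4 and C5 are both created in the C–C bond-forming event: the aminoindanol backbone of the catalyst shields one face of the homoenolate and fixes C4, and the compact approach of the glyoxylate carbonyl towards the enol OH places C5 syn, which appears as the cis lactone. The step needs homoenolate rather than acyl-anion (benzoin-type) reactivity, which the N-mesityl group secures by making the first addition reversible and favouring the extended enol. It needs cross- rather than self-annulation of the enal, secured by slow addition of 1 to an excess of the more electrophilic 2. It needs cis- and enantiocontrol, which rest on the chiral catalyst.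

Step 2
Reactants: 3 ethyl (2R,3S)-3-methyl-5-oxooxolane-2-carboxylate
Product: 4 (2R,3S)-3-methylpentane-1,2,5-triol
Conditions: LiAlH4, THF, 0 °C → rt; Na2SO4·10H2O quench
Reagents that add atoms: none
Why: Hydride reduction takes both the ethyl ester and the lactone to primary alcohols without touching C4 or C5; the three hydroxyls are then distinguished by position (1,2-diol versus isolated primary alcohol).

Step 3
Reactants: 4 (2R,3S)-3-methylpentane-1,2,5-triol
Product: 5 (3S)-3-[(4R)-2-(4-methoxyphenyl)-1,3-dioxolan-4-yl]butan-1-ol (acetal epimers)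
Conditions: 4-MeOC6H4CH(OMe)2, CSA (cat.), CH2Cl2, rt
Reagents that add atoms: 4-methoxybenzaldehyde dimethyl acetal, COc1ccc(cc1)C(OC)OC
Why: Acid-catalysed transacetalisation under thermodynamic control; the 1,2-diol forms the five-membered p-methoxybenzylidene acetal, and the only alternative ring with the remote hydroxyl would be seven-membered.

Step 4
Reactants: 5 (3S)-3-[(4R)-2-(4-methoxyphenyl)-1,3-dioxolan-4-yl]butan-1-ol
Product: 6 tert-butyl{(3S)-3-[(4R)-2-(4-methoxyphenyl)-1,3-dioxolan-4-yl]butoxy}dimethylsilane
Conditions: TBSCl, imidazole, DMF, 0 °C → rt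
Reagents that add atoms: tert-butyldimethylsilyl chloride, CC(C)(C)[Si](C)(C)Cl
Why: Standard silylation of a primary alcohol; the TBS ether withstands the aluminium hydride of step 5 and the aqueous Barbier conditions of step 12.

Step 5
Reactants: 6 tert-butyl{(3S)-3-[(4R)-2-(4-methoxyphenyl)-1,3-dioxolan-4-yl]butoxy}dimethylsilane
Product: 7 (2R,3S)-5-[(tert-butyldimethylsilyl)oxy]-2-[(4-methoxyphenyl)methoxy]-3-methylpentan-1-ol
Conditions: i-Bu2AlH (3 equiv), CH2Cl2, −78 → 0 °C; Rochelle salt
Reagents that add atoms: none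
Why: Regioselective reductive opening of a p-methoxybenzylidene acetal: the aluminium hydride binds the less hindered primary oxygen and cleaves its C–O bond, so the PMB group ends on the secondary O5 and C6 is released as the primary alcohol.

Step 6
Reactants: 7 (2R,3S)-5-[(tert-butyldimethylsilyl)oxy]-2-[(4-methoxyphenyl)methoxy]-3-methylpentan-1-ol
Product: 8 (2R,3S)-5-[(tert-butyldimethylsilyl)oxy]-2-[(4-methoxyphenyl)methoxy]-3-methylpentanal
Conditions: Dess–Martin periodinane, NaHCO3, CH2Cl2, 0 °C → rt; used crude
Reagents that add atoms: none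
Why: Dess–Martin oxidation under buffered, non-basic conditions gives the α-alkoxy aldehyde without epimerising C5.

Step 7
Reactants: 9 acrolein (prop-2-enal); 10 propargyl bromide (3-bromoprop-1-yne)
Product: 11 rac-hex-1-en-5-yn-3-ol
Conditions: Zn dust, THF/sat. aq. NH4Cl, 0 °C
Reagents that add atoms: none
Why: Zinc-mediated Barbier propargylation in aqueous medium; 1,2-addition to acrolein gives the racemic alcohol that is both allylic and homopropargylic.

Step 8
Reactants: 11 rac-hex-1-en-5-yn-3-ol
Product: 12 (3R)-hex-1-en-5-yn-3-ol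
Conditions: Ti(OiPr)4 (0.1 equiv), L-(+)-DIPT (0.15 equiv), t-BuOOH (0.6 equiv), 4 Å MS, CH2Cl2, −20 °C
Reagents that add atoms: none
Why: Sharpless kinetic resolution of a secondary allylic alcohol: with L-(+)-tartrate the (S)-enantiomer is epoxidised much faster, and the (R)-alcohol is recovered at a little over half conversion; this sets C8.

Step 9
Reactants: 12 (3R)-hex-1-en-5-yn-3-ol
Product: 15 (3R,5Z)-6-iodo-5-methylhexa-1,5-dien-3-ol, via E-alkenylalane 13 (not isolated), via cyclic Z-alkenylalane 14 (not isolated)
Conditions: AlMe3 (4 equiv), Cp2ZrCl2 (0.25 equiv), ClCH2CH2Cl, rt; then AlCl3 (0.5 equiv), 50 °C; then I2, THF, −30 → 0 °C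
Reagents that add atoms: trimethylaluminium, C[Al](C)C; iodine, II
Why: Negishi zirconium-catalysed carboalumination adds methyl and aluminium syn across the terminal alkyne; with a homopropargylic alkoxide the E-alkenylalane isomerises to the chelated Z isomer (a six-membered alkoxy-alane), and iodinolysis with retention gives the Z-iodoalkene carrying the C10 methyl. The alkyne reacts far faster than the monosubstituted alkene.

Step 10
Reactants: 15 (3R,5Z)-6-iodo-5-methylhexa-1,5-dien-3-ol; 16 2-(bromomethyl)prop-2-enoic acid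
Product: 18 (3R,5Z)-6-iodo-5-methylhexa-1,5-dien-3-yl 2-(bromomethyl)prop-2-enoate, via 2-(bromomethyl)prop-2-enoyl chloride 17 (not isolated)
Conditions: 16, (COCl)2, DMF (cat.), CH2Cl2, 0 °C → rt; then 15, 2,6-lutidine, CH2Cl2, −40 → 0 °C
Reagents that add atoms: none
Why: Acylation of a secondary alcohol by an acid chloride; the hindered pyridine base avoids nucleophilic amine catalysts, which would attack the 2-(bromomethyl)acrylate by SN2′.

Step 11
Reactants: 18 (3R,5Z)-6-iodo-5-methylhexa-1,5-dien-3-yl 2-(bromomethyl)prop-2-enoate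
Product: 19 (5R)-3-(bromomethyl)-5-[(2Z)-3-iodo-2-methylprop-2-en-1-yl]furan-2(5H)-one
Conditions: second-generation Grubbs catalyst (H2IMes)(PCy3)Cl2Ru=CHPh (5 mol %), CH2Cl2 (0.01 M), 40 °C
Reagents that add atoms: none
Why: Ring-closing metathesis of an allylic acrylate-type ester to a butenolide with loss of ethylene, as known for methacrylates; the carbene loads on the monosubstituted alkene, and the trisubstituted iodoalkene and the allylic bromide do not take part. No base is present that could enolise the butenolide at C8.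

Step 12
Reactants: 8 (2R,3S)-5-[(tert-butyldimethylsilyl)oxy]-2-[(4-methoxyphenyl)methoxy]-3-methylpentanal; 19 (5R)-3-(bromomethyl)-5-[(2Z)-3-iodo-2-methylprop-2-en-1-yl]furan-2(5H)-one
Product: 20 (4R,5R)-4-[(1R,2R,3S)-5-[(tert-butyldimethylsilyl)oxy]-1-hydroxy-2-[(4-methoxyphenyl)methoxy]-3-methylpentyl]-5-[(2Z)-3-iodo-2-methylprop-2-en-1-yl]-3-methylideneoxolan-2-one
Conditions: In powder (1.5 equiv), THF/H2O 3:1, rt
Reagents that add atoms: none
Why: Indium-mediated Barbier allylation with a 3-(bromomethyl)butenolide, a known route to β-(hydroxyalkyl)-α-methylene-γ-butyrolactones through γ-attack of the allylindium. C7 is set trans to the C8 side chain (approach anti to the allylic substituent), and the six-membered cyclic transition state of this ring-locked E-type allyl metal ties the aldehyde face to the allyl face, so C6 comes out syn to C7. That face is also the one favoured by chelation of trivalent indium between the aldehyde oxygen and the O5 PMB ether (5,6-syn), so reagent and substrate control are matched.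

Step 13
Reactants: 20 (the C6 alcohol from step 12)
Product: 21 (4S,5R)-4-[(1R,2R,3S)-1,5-bis[(tert-butyldimethylsilyl)oxy]-2-[(4-methoxyphenyl)methoxy]-3-methylpentyl]-5-[(2Z)-3-iodo-2-methylprop-2-en-1-yl]-3-methylideneoxolan-2-one
Conditions: TBSOTf, 2,6-lutidine, CH2Cl2, −78 → 0 °C
Reagents that add atoms: tert-butyldimethylsilyl trifluoromethanesulfonate, CC(C)(C)[Si](C)(C)OS(=O)(=O)C(F)(F)F
Why: Silyl triflate silylation of a hindered secondary alcohol; masking O6 prevents translactonisation to O6 and six-membered lactol formation with the C2 aldehyde, and leaves O5 as the only hydroxyl to acylate later. The descriptor at C7 changes only through CIP priorities.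

Step 14
Reactants: 21 (the bis-TBS ether from step 13)
Product: 22 (4S,5R)-4-[(1R,2R,3S)-1-[(tert-butyldimethylsilyl)oxy]-5-hydroxy-2-[(4-methoxyphenyl)methoxy]-3-methylpentyl]-5-[(2Z)-3-iodo-2-methylprop-2-en-1-yl]-3-methylideneoxolan-2-one
Conditions: HF·pyridine, pyridine, THF, 0 °C
Reagents that add atoms: none
Why: Rate-based selective cleavage of a primary TBS ether in the presence of a hindered secondary one with buffered HF·pyridine.

Step 15
Reactants: 22 (the primary alcohol from step 14)
Product: 23 (3S,4R,5R)-5-[(tert-butyldimethylsilyl)oxy]-5-[(2R,3S)-2-[(2Z)-3-iodo-2-methylprop-2-en-1-yl]-4-methylidene-5-oxooxolan-3-yl]-4-[(4-methoxyphenyl)methoxy]-3-methylpentanal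
Conditions: Dess–Martin periodinane, NaHCO3, CH2Cl2, 0 °C → rt
Reagents that add atoms: none
Why: Dess–Martin oxidation of the primary alcohol to the C2 aldehyde; the alkenyl iodide, PMB ether and methylene lactone are inert.

Step 16
Reactants: 23 (the aldehyde from step 15)
Product: 24 (3aS,4R,5R,6S,9Z,11aR)-4-[(tert-butyldimethylsilyl)oxy]-8-hydroxy-5-[(4-methoxyphenyl)methoxy]-6,10-dimethyl-3-methylidene-3a,4,5,6,7,8,11,11a-octahydrocyclodeca[b]furan-2(3H)-one (both C8-carbinol epimers)
Conditions: CrCl2 (10 equiv), NiCl2 (2 mol %), DMSO/THF 3:1, rt, slow addition of 23 to 0.003 M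
Reagents that add atoms: none
Why: Intramolecular Nozaki–Hiyama–Kishi reaction: nickel-catalysed insertion into the C–I bond, transmetalation to chromium and addition to the aldehyde close the ten-membered ring at high dilution with retention of the Z geometry. The lactone, methylene group, silyl and PMB ethers are inert to divalent chromium, and the new carbinol centre is erased in step 17.

Step 17
Reactants: 24 (the macrocyclic allylic alcohol from step 16)
Product: 25 (3aS,4R,5R,6S,9Z,11aR)-4-[(tert-butyldimethylsilyl)oxy]-5-[(4-methoxyphenyl)methoxy]-6,10-dimethyl-3-methylidene-3a,5,6,7,11,11a-hexahydrocyclodeca[b]furan-2,8(3H,4H)-dione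
Conditions: Dess–Martin periodinane, NaHCO3, CH2Cl2, 0 °C → rt
Reagents that add atoms: none
Why: Dess–Martin oxidation of the allylic alcohol gives the Z-enone; buffered conditions keep base away from the vinylogously acidic C9 methylene.

Step 18
Reactants: 25 (the enone from step 17)
Product: 26 (3aS,4R,5R,6S,9Z,11aR)-4-[(tert-butyldimethylsilyl)oxy]-5-hydroxy-6,10-dimethyl-3-methylidene-3a,5,6,7,11,11a-hexahydrocyclodeca[b]furan-2,8(3H,4H)-dione
Conditions: DDQ, CH2Cl2/pH 7 phosphate buffer, 0 °C
Reagents that add atoms: none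
Why: Oxidative cleavage of the PMB ether by DDQ in wet buffered solvent; the silyl ether, enone and lactone are unaffected.

Step 19
Reactants: 27 tiglic acid [(2E)-2-methylbut-2-enoic acid]
Product: 28 (2E)-2-methylbut-2-en-1-ol
Conditions: LiAlH4, Et2O, 0 °C → rt
Reagents that add atoms: none
Why: Hydride reduction of the α-methyl acrylic acid to the allylic alcohol by 1,2-reduction.

Step 20
Reactants: 28 (2E)-2-methylbut-2-en-1-ol
Product: 29 [(2S,3S)-2,3-dimethyloxiran-2-yl]methanol
Conditions: Ti(OiPr)4 (0.1 equiv), L-(+)-DET (0.12 equiv), t-BuOOH, 4 Å MS, CH2Cl2, −20 °C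
Reagents that add atoms: tert-butyl hydroperoxide, CC(C)(C)OO
Why: Sharpless asymmetric epoxidation of a trisubstituted E-allylic alcohol; the L-(+)-tartrate catalyst delivers oxygen to the face that gives the (2S,3S)-epoxy alcohol and sets both epoxide centres.

Step 21
Reactants: 29 [(2S,3S)-2,3-dimethyloxiran-2-yl]methanol
Product: 30 (2R,3S)-2,3-dimethyloxirane-2-carboxylic acid
Conditions: RuCl3 (2 mol %), NaIO4 (4 equiv), MeCN/EtOAc/H2O, 0 °C → rt
Reagents that add atoms: water, O; sodium periodate, [Na+].[O-]I(=O)(=O)=O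
Why: Ruthenium tetroxide generated from RuCl3 and NaIO4 oxidises the primary epoxy alcohol to the glycidic acid without opening the epoxide; the C2 descriptor changes from S to R only through CIP priorities.

Step 22
Reactants: 26 (the C5 alcohol from step 18); 30 (2R,3S)-2,3-dimethyloxirane-2-carboxylic acid
Product: 32 (3aS,4R,5R,6S,9Z,11aR)-4-[(tert-butyldimethylsilyl)oxy]-6,10-dimethyl-3-methylidene-2,8-dioxo-2,3,3a,4,5,6,7,8,11,11a-decahydrocyclodeca[b]furan-5-yl (2R,3S)-2,3-dimethyloxirane-2-carboxylate, via mixed anhydride 31 (not isolated)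
Conditions: 30, 2,4,6-Cl3C6H2COCl, Et3N, toluene, rt; then 26, DMAP, toluene, rt
Reagents that add atoms: none
Why: Yamaguchi esterification: the acid is activated as its mixed anhydride and transferred by DMAP to the hindered secondary O5 hydroxyl. O6 is silylated, so no regiochemical question arises, and the amine bases are too weak to enolise the enone at C9 at room temperature.

Step 23
Reactants: 32 (the silyl-protected ester from step 22)
Product: 33 target, (3aR,4R,5R,6S,9Z,11aR)-4-hydroxy-6,10-dimethyl-3-methylidene-2,8-dioxo-2,3,3a,4,5,6,7,8,11,11a-decahydrocyclodeca[b]furan-5-yl (2R,3S)-2,3-dimethyloxirane-2-carboxylate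
Conditions: HF·pyridine, pyridine, THF, 0 °C → rt
Reagents that add atoms: none
Why: Desilylation with buffered HF·pyridine generates no alkoxide, so there should be no O5→O6 acyl shift, no translactonisation to O6 and no elimination across C8–C9; the glycidic ester and both Michael acceptors are stable to these conditions.

## Compound list

1 | crotonaldehyde, (E)-but-2-enal | C/C=C/C=O | starting material
2 | ethyl glyoxylate | CCOC(=O)C=O | starting material
3 | ethyl (2R,3S)-3-methyl-5-oxooxolane-2-carboxylate | CCOC(=O)[C@@H]1OC(=O)C[C@@H]1C | intermediate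
4 | (2R,3S)-3-methylpentane-1,2,5-triol | OC[C@H](O)[C@@H](C)CCO | intermediate
5 | (3S)-3-[(4R)-2-(4-methoxyphenyl)-1,3-dioxolan-4-yl]butan-1-ol (acetal epimers) | COc1ccc(cc1)C1OC[C@H](O1)[C@@H](C)CCO | intermediate
6 | tert-butyl{(3S)-3-[(4R)-2-(4-methoxyphenyl)-1,3-dioxolan-4-yl]butoxy}dimethylsilane | COc1ccc(cc1)C1OC[C@H](O1)[C@@H](C)CCO[Si](C)(C)C(C)(C)C | intermediate
7 | (2R,3S)-5-[(tert-butyldimethylsilyl)oxy]-2-[(4-methoxyphenyl)methoxy]-3-methylpentan-1-ol | OC[C@H](OCc1ccc(OC)cc1)[C@@H](C)CCO[Si](C)(C)C(C)(C)C | intermediate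
8 | (2R,3S)-5-[(tert-butyldimethylsilyl)oxy]-2-[(4-methoxyphenyl)methoxy]-3-methylpentanal | O=C[C@H](OCc1ccc(OC)cc1)[C@@H](C)CCO[Si](C)(C)C(C)(C)C | intermediate
9 | acrolein, prop-2-enal | C=CC=O | starting material
10 | propargyl bromide, 3-bromoprop-1-yne | C#CCBr | starting material
11 | rac-hex-1-en-5-yn-3-ol | C=CC(O)CC#C | intermediate
12 | (3R)-hex-1-en-5-yn-3-ol | C=C[C@H](O)CC#C | intermediate
13 | [(1E,4R)-4-[(dimethylalumanyl)oxy]-2-methylhexa-1,5-dien-1-yl]dimethylalumane (E-alkenylalane) | C=C[C@H](O[Al](C)C)C/C(C)=C/[Al](C)C | intermediate (not isolated)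
14 | (6R)-6-ethenyl-2,4-dimethyl-5,6-dihydro-2H-1,2-oxaluminine (cyclic Z-alkenylalane) | C=C[C@H]1CC(C)=C[Al](C)O1 | intermediate (not isolated)
15 | (3R,5Z)-6-iodo-5-methylhexa-1,5-dien-3-ol | C=C[C@H](O)C/C(C)=C\I | intermediate
16 | 2-(bromomethyl)prop-2-enoic acid | OC(=O)C(=C)CBr | starting material
17 | 2-(bromomethyl)prop-2-enoyl chloride | ClC(=O)C(=C)CBr | intermediate (not isolated)
18 | (3R,5Z)-6-iodo-5-methylhexa-1,5-dien-3-yl 2-(bromomethyl)prop-2-enoate | C=C[C@H](OC(=O)C(=C)CBr)C/C(C)=C\I | intermediate
19 | (5R)-3-(bromomethyl)-5-[(2Z)-3-iodo-2-methylprop-2-en-1-yl]furan-2(5H)-one | BrCC1=C[C@@H](C/C(C)=C\I)OC1=O | intermediate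
20 | (4R,5R)-4-[(1R,2R,3S)-5-[(tert-butyldimethylsilyl)oxy]-1-hydroxy-2-[(4-methoxyphenyl)methoxy]-3-methylpentyl]-5-[(2Z)-3-iodo-2-methylprop-2-en-1-yl]-3-methylideneoxolan-2-one | C=C1C(=O)O[C@H](C/C(C)=C\I)[C@H]1[C@@H](O)[C@H](OCc2ccc(OC)cc2)[C@@H](C)CCO[Si](C)(C)C(C)(C)C | intermediate
21 | (4S,5R)-4-[(1R,2R,3S)-1,5-bis[(tert-butyldimethylsilyl)oxy]-2-[(4-methoxyphenyl)methoxy]-3-methylpentyl]-5-[(2Z)-3-iodo-2-methylprop-2-en-1-yl]-3-methylideneoxolan-2-one | C=C1C(=O)O[C@H](C/C(C)=C\I)[C@H]1[C@@H](O[Si](C)(C)C(C)(C)C)[C@H](OCc2ccc(OC)cc2)[C@@H](C)CCO[Si](C)(C)C(C)(C)C | intermediate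
22 | (4S,5R)-4-[(1R,2R,3S)-1-[(tert-butyldimethylsilyl)oxy]-5-hydroxy-2-[(4-methoxyphenyl)methoxy]-3-methylpentyl]-5-[(2Z)-3-iodo-2-methylprop-2-en-1-yl]-3-methylideneoxolan-2-one | C=C1C(=O)O[C@H](C/C(C)=C\I)[C@H]1[C@@H](O[Si](C)(C)C(C)(C)C)[C@H](OCc2ccc(OC)cc2)[C@@H](C)CCO | intermediate
23 | (3S,4R,5R)-5-[(tert-butyldimethylsilyl)oxy]-5-[(2R,3S)-2-[(2Z)-3-iodo-2-methylprop-2-en-1-yl]-4-methylidene-5-oxooxolan-3-yl]-4-[(4-methoxyphenyl)methoxy]-3-methylpentanal | C=C1C(=O)O[C@H](C/C(C)=C\I)[C@H]1[C@@H](O[Si](C)(C)C(C)(C)C)[C@H](OCc2ccc(OC)cc2)[C@@H](C)CC=O | intermediate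
24 | (3aS,4R,5R,6S,9Z,11aR)-4-[(tert-butyldimethylsilyl)oxy]-8-hydroxy-5-[(4-methoxyphenyl)methoxy]-6,10-dimethyl-3-methylidene-3a,4,5,6,7,8,11,11a-octahydrocyclodeca[b]furan-2(3H)-one (C8 epimers) | C=C1C(=O)O[C@@H]2C/C(C)=C\C(O)C[C@H](C)[C@@H](OCc3ccc(OC)cc3)[C@H](O[Si](C)(C)C(C)(C)C)[C@@H]12 | intermediate
25 | (3aS,4R,5R,6S,9Z,11aR)-4-[(tert-butyldimethylsilyl)oxy]-5-[(4-methoxyphenyl)methoxy]-6,10-dimethyl-3-methylidene-3a,5,6,7,11,11a-hexahydrocyclodeca[b]furan-2,8(3H,4H)-dione | C=C1C(=O)O[C@@H]2C/C(C)=C\C(=O)C[C@H](C)[C@@H](OCc3ccc(OC)cc3)[C@H](O[Si](C)(C)C(C)(C)C)[C@@H]12 | intermediate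
26 | (3aS,4R,5R,6S,9Z,11aR)-4-[(tert-butyldimethylsilyl)oxy]-5-hydroxy-6,10-dimethyl-3-methylidene-3a,5,6,7,11,11a-hexahydrocyclodeca[b]furan-2,8(3H,4H)-dione | C=C1C(=O)O[C@@H]2C/C(C)=C\C(=O)C[C@H](C)[C@@H](O)[C@H](O[Si](C)(C)C(C)(C)C)[C@@H]12 | intermediate
27 | tiglic acid, (2E)-2-methylbut-2-enoic acid | C/C=C(\C)C(=O)O | starting material
28 | (2E)-2-methylbut-2-en-1-ol | C/C=C(\C)CO | intermediate
29 | [(2S,3S)-2,3-dimethyloxiran-2-yl]methanol | OC[C@]1(C)O[C@H]1C | intermediate
30 | (2R,3S)-2,3-dimethyloxirane-2-carboxylic acid | OC(=O)[C@]1(C)O[C@H]1C | intermediate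
31 | (2R,3S)-2,3-dimethyloxirane-2-carboxylic 2,4,6-trichlorobenzoic anhydride (mixed anhydride) | O=C(OC(=O)[C@]1(C)O[C@H]1C)c1c(Cl)cc(Cl)cc1Cl | intermediate (not isolated)
32 | (3aS,4R,5R,6S,9Z,11aR)-4-[(tert-butyldimethylsilyl)oxy]-6,10-dimethyl-3-methylidene-2,8-dioxo-2,3,3a,4,5,6,7,8,11,11a-decahydrocyclodeca[b]furan-5-yl (2R,3S)-2,3-dimethyloxirane-2-carboxylate | C=C1C(=O)O[C@@H]2C/C(C)=C\C(=O)C[C@H](C)[C@@H](OC(=O)[C@]3(C)O[C@H]3C)[C@H](O[Si](C)(C)C(C)(C)C)[C@@H]12 | intermediate
33 | (3aR,4R,5R,6S,9Z,11aR)-4-hydroxy-6,10-dimethyl-3-methylidene-2,8-dioxo-2,3,3a,4,5,6,7,8,11,11a-decahydrocyclodeca[b]furan-5-yl (2R,3S)-2,3-dimethyloxirane-2-carboxylate | C=C1C(=O)O[C@@H]2C/C(C)=C\C(=O)C[C@H](C)[C@@H](OC(=O)[C@]3(C)O[C@H]3C)[C@H](O)[C@@H]12 | target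

## Step count and weakest steps

Total: 23 steps. Longest linear sequence: 15 steps (steps 1–6, 12–18, 22, 23, from crotonaldehyde). The butenolide branch (steps 7–11) and the acid branch (steps 19–21) are convergent.

**Step 1 (key step).** The most likely failure is erosion of cis- and enantioselectivity with so small and reactive an electrophile, together with loss of material to self-annulation of the enal, acyl-anion pathways and oligomerisation of the glyoxylate. Fallback, setting out from 2 and returning at 4: reagent-controlled syn-crotylboration of 2 with the appropriate antipode of (Z)-crotyldiisopinocampheylborane would give ethyl (2R,3S)-2-hydroxy-3-methylpent-4-enoate F1. LiAlH4 reduction would give (2R,3S)-3-methylpent-4-ene-1,2-diol F2. Hydroboration of the terminal alkene (9-BBN, then H2O2/NaOH) would give triol 4.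

**Step 12 (Barbier union).** The risk is that chelation by the PMB ether is too weak in water, so that the aldehyde's non-chelated facial preference opposes the face demanded by the cyclic transition state and selectivity at C6 erodes; protonolysis of the allylindium would also cost the butenolide. Oxidation–reduction at C6 is not an option, because a C6 ketone would pull the exocyclic alkene into conjugation. Fallback, setting out from 15 and 8 and returning at 20: 15 would be acylated (DCC, DMAP) with 2-[(tributylstannyl)methyl]prop-2-enoic acid to give (3R,5Z)-6-iodo-5-methylhexa-1,5-dien-3-yl 2-[(tributylstannyl)methyl]prop-2-enoate F3. Ring-closing metathesis would give (5R)-5-[(2Z)-3-iodo-2-methylprop-2-en-1-yl]-3-[(tributylstannyl)methyl]furan-2(5H)-one F4. F4 would be added to 8 precomplexed with MgBr2·OEt2 in CH2Cl2 at low temperature. In this open, Lewis-acid-mediated allylstannane addition the aldehyde face is fixed by the magnesium chelate and the allyl face by C8 independently, and the two together define 20.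

**Step 16 (ring closure).** Closure of a ten-membered ring is slow, so oligomerisation and proto-deiodination of the alkenylchromium may dominate. Fallback, setting out from 22 and returning at 25, closing the same bond by acylation at the ketone oxidation level: 22 would be stannylated ((Bu3Sn)2, Pd(PPh3)4) to (4S,5R)-4-[(1R,2R,3S)-1-[(tert-butyldimethylsilyl)oxy]-5-hydroxy-2-[(4-methoxyphenyl)methoxy]-3-methylpentyl]-3-methylidene-5-[(2Z)-2-methyl-3-(tributylstannyl)prop-2-en-1-yl]oxolan-2-one F5. Oxidation (TEMPO, PhI(OAc)2, then NaClO2) would give the corresponding (3S,4R,5R)-pentanoic acid F6. This would be converted with 1-chloro-N,N,2-trimethylprop-1-en-1-amine into the acid chloride F7, and an intramolecular Stille acylation at high dilution would give enone 25 directly, with retention of the alkene geometry.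

**Step 11 (with step 10).** The electron-poor 1,1-disubstituted bromomethylacrylate may turn over slowly, the allylic bromide may degrade the ruthenium carbene, and in step 10 the base may attack the bromide by SN2′. Fallback, setting out from 15 and returning at 19: 15 would be esterified (DCC, DMAP) with 2-{[(tert-butyldimethylsilyl)oxy]methyl}prop-2-enoic acid to give (3R,5Z)-6-iodo-5-methylhexa-1,5-dien-3-yl 2-{[(tert-butyldimethylsilyl)oxy]methyl}prop-2-enoate F8. Metathesis would give (5R)-3-{[(tert-butyldimethylsilyl)oxy]methyl}-5-[(2Z)-3-iodo-2-methylprop-2-en-1-yl]furan-2(5H)-one F9. Desilylation (HF·pyridine) would give (5R)-3-(hydroxymethyl)-5-[(2Z)-3-iodo-2-methylprop-2-en-1-yl]furan-2(5H)-one F10, and Appel bromination (CBr4, PPh3) would give 19.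

**Step 22 (esterification).** The γ-hydroxy ketone 26 may close to a transannular hemiketal that withdraws the hydroxyl; O5 is hindered; and the amine bases may slowly cause elimination across C8–C9 or isomerisation of the exocyclic alkene. Fallback, setting out from 21 and returning at 32, acylating before the ring and the enone exist: DDQ on 21 would give (4S,5R)-4-[(1R,2R,3S)-1,5-bis[(tert-butyldimethylsilyl)oxy]-2-hydroxy-3-methylpentyl]-5-[(2Z)-3-iodo-2-methylprop-2-en-1-yl]-3-methylideneoxolan-2-one F11. Yamaguchi esterification with 30 (through 31) would give (1R,2R,3S)-1,5-bis[(tert-butyldimethylsilyl)oxy]-1-[(2R,3S)-2-[(2Z)-3-iodo-2-methylprop-2-en-1-yl]-4-methylidene-5-oxooxolan-3-yl]-3-methylpentan-2-yl (2R,3S)-2,3-dimethyloxirane-2-carboxylate F12. Selective cleavage of the primary silyl ether would give the 5-hydroxy compound F13, Dess–Martin oxidation the 5-oxo compound F14, and the Nozaki–Hiyama–Kishi closure (3aS,4R,5R,6S,9Z,11aR)-4-[(tert-butyldimethylsilyl)oxy]-8-hydroxy-6,10-dimethyl-3-methylidene-2-oxo-2,3,3a,4,5,6,7,8,11,11a-decahydrocyclodeca[b]furan-5-yl (2R,3S)-2,3-dimethyloxirane-2-carboxylate F15. Oxidation of F15 would give 32. The price is exposure of the glycidic ester to divalent chromium.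

## Further compounds

F1 | step 1 | ethyl (2R,3S)-2-hydroxy-3-methylpent-4-enoate | CCOC(=O)[C@H](O)[C@@H](C)C=C
F2 | step 1 | (2R,3S)-3-methylpent-4-ene-1,2-diol | OC[C@H](O)[C@@H](C)C=C
F3 | step 12 | (3R,5Z)-6-iodo-5-methylhexa-1,5-dien-3-yl 2-[(tributylstannyl)methyl]prop-2-enoate | C=C[C@H](OC(=O)C(=C)C[Sn](CCCC)(CCCC)CCCC)C/C(C)=C\I
F4 | step 12 | (5R)-5-[(2Z)-3-iodo-2-methylprop-2-en-1-yl]-3-[(tributylstannyl)methyl]furan-2(5H)-one | CCCC[Sn](CCCC)(CCCC)CC1=C[C@@H](C/C(C)=C\I)OC1=O
F5 | step 16 | (4S,5R)-4-[(1R,2R,3S)-1-[(tert-butyldimethylsilyl)oxy]-5-hydroxy-2-[(4-methoxyphenyl)methoxy]-3-methylpentyl]-3-methylidene-5-[(2Z)-2-methyl-3-(tributylstannyl)prop-2-en-1-yl]oxolan-2-one | C=C1C(=O)O[C@H](C/C(C)=C\[Sn](CCCC)(CCCC)CCCC)[C@H]1[C@@H](O[Si](C)(C)C(C)(C)C)[C@H](OCc2ccc(OC)cc2)[C@@H](C)CCO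
F6 | step 16 | (3S,4R,5R)-5-[(tert-butyldimethylsilyl)oxy]-4-[(4-methoxyphenyl)methoxy]-3-methyl-5-[(2R,3S)-4-methylidene-2-[(2Z)-2-methyl-3-(tributylstannyl)prop-2-en-1-yl]-5-oxooxolan-3-yl]pentanoic acid | C=C1C(=O)O[C@H](C/C(C)=C\[Sn](CCCC)(CCCC)CCCC)[C@H]1[C@@H](O[Si](C)(C)C(C)(C)C)[C@H](OCc2ccc(OC)cc2)[C@@H](C)CC(=O)O
F7 | step 16 | (3S,4R,5R)-5-[(tert-butyldimethylsilyl)oxy]-4-[(4-methoxyphenyl)methoxy]-3-methyl-5-[(2R,3S)-4-methylidene-2-[(2Z)-2-methyl-3-(tributylstannyl)prop-2-en-1-yl]-5-oxooxolan-3-yl]pentanoyl chloride | C=C1C(=O)O[C@H](C/C(C)=C\[Sn](CCCC)(CCCC)CCCC)[C@H]1[C@@H](O[Si](C)(C)C(C)(C)C)[C@H](OCc2ccc(OC)cc2)[C@@H](C)CC(=O)Cl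
F8 | step 11 | (3R,5Z)-6-iodo-5-methylhexa-1,5-dien-3-yl 2-{[(tert-butyldimethylsilyl)oxy]methyl}prop-2-enoate | C=C[C@H](OC(=O)C(=C)CO[Si](C)(C)C(C)(C)C)C/C(C)=C\I
F9 | step 11 | (5R)-3-{[(tert-butyldimethylsilyl)oxy]methyl}-5-[(2Z)-3-iodo-2-methylprop-2-en-1-yl]furan-2(5H)-one | CC(C)(C)[Si](C)(C)OCC1=C[C@@H](C/C(C)=C\I)OC1=O
F10 | step 11 | (5R)-3-(hydroxymethyl)-5-[(2Z)-3-iodo-2-methylprop-2-en-1-yl]furan-2(5H)-one | OCC1=C[C@@H](C/C(C)=C\I)OC1=O
F11 | step 22 | (4S,5R)-4-[(1R,2R,3S)-1,5-bis[(tert-butyldimethylsilyl)oxy]-2-hydroxy-3-methylpentyl]-5-[(2Z)-3-iodo-2-methylprop-2-en-1-yl]-3-methylideneoxolan-2-one | C=C1C(=O)O[C@H](C/C(C)=C\I)[C@H]1[C@@H](O[Si](C)(C)C(C)(C)C)[C@H](O)[C@@H](C)CCO[Si](C)(C)C(C)(C)C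
F12 | step 22 | (1R,2R,3S)-1,5-bis[(tert-butyldimethylsilyl)oxy]-1-[(2R,3S)-2-[(2Z)-3-iodo-2-methylprop-2-en-1-yl]-4-methylidene-5-oxooxolan-3-yl]-3-methylpentan-2-yl (2R,3S)-2,3-dimethyloxirane-2-carboxylate | C=C1C(=O)O[C@H](C/C(C)=C\I)[C@H]1[C@@H](O[Si](C)(C)C(C)(C)C)[C@H](OC(=O)[C@]2(C)O[C@H]2C)[C@@H](C)CCO[Si](C)(C)C(C)(C)C
F13 | step 22 | (1R,2R,3S)-1-[(tert-butyldimethylsilyl)oxy]-5-hydroxy-1-[(2R,3S)-2-[(2Z)-3-iodo-2-methylprop-2-en-1-yl]-4-methylidene-5-oxooxolan-3-yl]-3-methylpentan-2-yl (2R,3S)-2,3-dimethyloxirane-2-carboxylate | C=C1C(=O)O[C@H](C/C(C)=C\I)[C@H]1[C@@H](O[Si](C)(C)C(C)(C)C)[C@H](OC(=O)[C@]2(C)O[C@H]2C)[C@@H](C)CCO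
F14 | step 22 | (1R,2R,3S)-1-[(tert-butyldimethylsilyl)oxy]-1-[(2R,3S)-2-[(2Z)-3-iodo-2-methylprop-2-en-1-yl]-4-methylidene-5-oxooxolan-3-yl]-3-methyl-5-oxopentan-2-yl (2R,3S)-2,3-dimethyloxirane-2-carboxylate | C=C1C(=O)O[C@H](C/C(C)=C\I)[C@H]1[C@@H](O[Si](C)(C)C(C)(C)C)[C@H](OC(=O)[C@]2(C)O[C@H]2C)[C@@H](C)CC=O
F15 | step 22 | (3aS,4R,5R,6S,9Z,11aR)-4-[(tert-butyldimethylsilyl)oxy]-8-hydroxy-6,10-dimethyl-3-methylidene-2-oxo-2,3,3a,4,5,6,7,8,11,11a-decahydrocyclodeca[b]furan-5-yl (2R,3S)-2,3-dimethyloxirane-2-carboxylate (C8 epimers) | C=C1C(=O)O[C@@H]2C/C(C)=C\C(O)C[C@H](C)[C@@H](OC(=O)[C@]3(C)O[C@H]3C)[C@H](O[Si](C)(C)C(C)(C)C)[C@@H]12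
A1 | alternative 1 | 7-{[(tert-butyldimethylsilyl)oxy]methyl}-2-{1-[(4-methoxyphenyl)methoxy]-2-methyl-3-[(triisopropylsilyl)oxy]propyl}-3-oxabicyclo[3.2.0]heptan-6-one (cyclobutanone fused to tetrahydrofuran) | O=C1[C@@H]2CO[C@@H]([C@H](OCc3ccc(OC)cc3)[C@@H](C)CO[Si](C(C)C)(C(C)C)C(C)C)[C@@H]2[C@H]1CO[Si](C)(C)C(C)(C)C
A2 | alternative 2 | ten-membered 2-(tert-butyldimethylsilyloxy)-1(10),2-diene lactone with Z C10=C1 (masked enone) carrying the C5 PMB ether and the C6 TBS ether | C1C(=O)O[C@@H]2C/C(C)=C\C(O[Si](C)(C)C(C)(C)C)=C\[C@H](C)[C@@H](OCc3ccc(OC)cc3)[C@H](O[Si](C)(C)C(C)(C)C)[C@@H]12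
A3 | alternative 3 | 6-substituted 4-methyl-5,6-dihydro-2H-pyran-2-one holding C8 and the cis C9/C2 geometry | CC1=CC(=O)O[C@H](C1)[C@H](CCOCc2ccc(OC)cc2)[C@@H](O[Si](C)(C)C(C)(C)C)[C@H](OCOC)[C@@H](C)CO[Si](C)(C)C(C)(C)C
A4 | alternative 3 | [(1-methoxy-3-methylbuta-1,3-dien-1-yl)oxy]trimethylsilane (silyl dienolate of methyl 3-methylbut-2-enoate) | COC(=CC(C)=C)O[Si](C)(C)C
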